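**Retrosynthetic overview**
- Maleimide ring (formed last): the C3=C4 bond and the imide C–N bond come from aldol addition, N-acylation and dehydration between a chroman-bearing propanoate ester and a 4-silyloxyphenyl α-keto amide.
- Key C–C bond: the aryl–CH2 bond of that ester, from Pd-catalysed coupling of an enantiopure 7-bromochroman-3-ol with a zinc ester homoenolate (a propanoate β-carbanion). Both carbons are electrophilic in their ordinary forms (aryl bromide, acrylate β-carbon).
- Stereocentre: the (S)-chroman-3-ol comes from 7-bromo-2,2-dimethyl-2H-chromene by Jacobsen epoxidation and hydride opening at the benzylic carbon.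
- Pyran ring (formed first): the chromene comes from 4-bromo-2-hydroxybenzaldehyde and an isobutenyl Grignard reagent through o-quinone methide oxa-6π electrocyclisation.

Assumption: the SMILES stereocentre is read as (S) at C3 of the chroman; 2 and 8 are bought as THF solutions and 10 as a catalogue solid.

**Step 1**
Reactants: 1 4-bromo-2-hydroxybenzaldehyde; 2 (2-methylprop-1-en-1-yl)magnesium bromide
Product: 5 7-bromo-2,2-dimethyl-2H-chromene, via allylic alcohol 3 (not isolated), via quinone methide 4 (not isolated)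
Conditions: 2 (2.5 equiv), THF, −78 to 0 °C; 1 M HCl quench; crude 3, TsOH·H2O (5 mol %), toluene, 80 °C
Reagents that add atoms: none
Why: Grignard 1,2-addition to the aldehyde (the first equivalent is spent on the phenol), then acid-promoted loss of water from the o-hydroxybenzylic allylic alcohol gives an o-quinone methide that closes by oxa-6π electrocyclisation; the bromine para to the formyl group ends at C7 and no stereocentre is formed.

**Step 2**
Reactants: 5 7-bromo-2,2-dimethyl-2H-chromene
Product: 6 (1aS,7bS)-5-bromo-2,2-dimethyl-1a,7b-dihydro-2H-oxireno[2,3-c]chromene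
Conditions: (S,S)-(salen)MnCl (4 mol %; salen = N,N'-bis(3,5-di-tert-butylsalicylidene)cyclohexane-1,2-diamine dianion), 4-phenylpyridine N-oxide (20 mol %), aq. NaOCl (pH 11.3), CH2Cl2, 0 °C
Reagents that add atoms: sodium hypochlorite, [Na+].[O-]Cl
Why: Jacobsen–Katsuki epoxidation, for which 2,2-dimethylchromenes are among the best substrates (usually >95% ee); the (S,S)-catalyst gives the (3S,4S)-epoxide in chroman numbering, which fixes the configuration of the future C3 carbinol.

**Step 3**
Reactants: 6 (1aS,7bS)-5-bromo-2,2-dimethyl-1a,7b-dihydro-2H-oxireno[2,3-c]chromene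
Product: 7 (3S)-7-bromo-2,2-dimethyl-3,4-dihydro-2H-chromen-3-ol
Conditions: LiAlH4 (0.6 equiv), THF, 0 °C; then H2O, aq. NaOH
Reagents that add atoms: none
Why: Regioselective SN2 hydride opening of the epoxide at the benzylic C4, which is activated and far less hindered than C3 beside the gem-dimethyl carbon; the C3–O bond is untouched so C3 stays (S), and the aryl bromide survives at 0 °C.

**Step 4**
Reactants: 7 (3S)-7-bromo-2,2-dimethyl-3,4-dihydro-2H-chromen-3-ol; 8 (3-ethoxy-3-oxopropyl)zinc bromide
Product: 9 ethyl 3-[(3S)-3-hydroxy-2,2-dimethyl-3,4-dihydro-2H-chromen-7-yl]propanoate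
Conditions: 8 (2.2 equiv, 0.5 M in THF, slow addition), Pd(OAc)2 (2 mol %), SPhos (4 mol %), THF, 25 to 50 °C
Reagents that add atoms: none
Why: Negishi cross-coupling of a zinc ester homoenolate, which makes the propanoate β-carbon the nucleophile and joins it to the aryl bromide carbon regiospecifically at C7; it is run on the unprotected alcohol, where slow addition of the weakly basic alkylzinc and fast reductive elimination from the SPhos–palladium complex outpace protonation and β-hydride elimination; the stereocentre is not involved.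

**Step 5**
Reactants: 10 methyl 2-(4-hydroxyphenyl)-2-oxoacetate
Product: 12 2-{4-[(tert-butyldimethylsilyl)oxy]phenyl}-2-oxoacetamide, via keto amide 11 (not isolated)
Conditions: NH3 (7 M in MeOH), 0 °C; evaporate; TBSCl, imidazole, DMF, 25 °C
Reagents that add atoms: ammonia, N; tert-butyldimethylsilyl chloride, CC(C)(C)[Si](C)(C)Cl
Why: Ammonolysis of the activated α-keto ester is fast at 0 °C, and imidazole-mediated silylation is selective for the phenol over the primary amide; the silyl ether stops a para-phenoxide from deactivating the ketone in step 6.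

**Step 6**
Reactants: 9 ethyl 3-[(3S)-3-hydroxy-2,2-dimethyl-3,4-dihydro-2H-chromen-7-yl]propanoate; 12 2-{4-[(tert-butyldimethylsilyl)oxy]phenyl}-2-oxoacetamide
Product: 16 asperimide C (3-{[(3S)-3-hydroxy-2,2-dimethyl-3,4-dihydro-2H-chromen-7-yl]methyl}-4-(4-hydroxyphenyl)-1H-pyrrole-2,5-dione), via aldol adduct 13 (not isolated), via silylated hydroxysuccinimide 14 (not isolated), via hydroxysuccinimide 15 (not isolated)
Conditions: 9, LiN(iPr)2 (2.2 equiv), THF, −78 °C; add 12 pre-mixed with LiN(SiMe3)2 (1.05 equiv) in THF at −78 °C; −78 to 25 °C; Bu4NF, 0 °C; then 2 M HCl, 25 °C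
Reagents that add atoms: none
Why: Crossed aldol addition of the lithium ester enolate to the non-enolisable, strongly electrophilic keto group of 12, then 5-exo-trig N-acylation by the ethyl ester (imide closure), fluoride desilylation and acid-promoted dehydration — a strong-base variant of the Faul-type maleimide condensation (acetic ester plus glyoxamide); the two transient sp3 centres vanish on dehydration and the remote chromanol centre is unaffected.

**Compound list**
1 | 4-bromo-2-hydroxybenzaldehyde | O=Cc1ccc(Br)cc1O | starting material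
2 | (2-methylprop-1-en-1-yl)magnesium bromide | CC(C)=C[Mg]Br | starting material
3 | 5-bromo-2-(1-hydroxy-3-methylbut-2-en-1-yl)phenol (racemic) | CC(C)=CC(O)c1ccc(Br)cc1O | intermediate
4 | 3-bromo-6-(3-methylbut-2-en-1-ylidene)cyclohexa-2,4-dien-1-one | CC(C)=CC=C1C=CC(Br)=CC1=O | intermediate
5 | 7-bromo-2,2-dimethyl-2H-chromene | CC1(C)C=Cc2ccc(Br)cc2O1 | intermediate
6 | (1aS,7bS)-5-bromo-2,2-dimethyl-1a,7b-dihydro-2H-oxireno[2,3-c]chromene, i.e. (3S,4S)-7-bromo-3,4-epoxy-2,2-dimethylchroman | CC1(C)Oc2cc(Br)ccc2[C@@H]3O[C@H]13 | intermediate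
7 | (3S)-7-bromo-2,2-dimethyl-3,4-dihydro-2H-chromen-3-ol | CC1(C)Oc2cc(Br)ccc2C[C@@H]1O | intermediate
8 | (3-ethoxy-3-oxopropyl)zinc bromide | CCOC(=O)CC[Zn]Br | starting material
9 | ethyl 3-[(3S)-3-hydroxy-2,2-dimethyl-3,4-dihydro-2H-chromen-7-yl]propanoate | CC1(C)Oc2cc(CCC(=O)OCC)ccc2C[C@@H]1O | intermediate
10 | methyl 2-(4-hydroxyphenyl)-2-oxoacetate | COC(=O)C(=O)c1ccc(O)cc1 | starting material
11 | 2-(4-hydroxyphenyl)-2-oxoacetamide | NC(=O)C(=O)c1ccc(O)cc1 | intermediate
12 | 2-{4-[(tert-butyldimethylsilyl)oxy]phenyl}-2-oxoacetamide | NC(=O)C(=O)c1ccc(O[Si](C)(C)C(C)(C)C)cc1 | intermediate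
13 | ethyl 4-amino-3-{4-[(tert-butyldimethylsilyl)oxy]phenyl}-3-hydroxy-2-{[(3S)-3-hydroxy-2,2-dimethyl-3,4-dihydro-2H-chromen-7-yl]methyl}-4-oxobutanoate (diastereomer mixture at C2 and C3) | CC1(C)Oc2cc(CC(C(=O)OCC)C(O)(C(N)=O)c3ccc(O[Si](C)(C)C(C)(C)C)cc3)ccc2C[C@@H]1O | intermediate
14 | 3-{4-[(tert-butyldimethylsilyl)oxy]phenyl}-3-hydroxy-4-{[(3S)-3-hydroxy-2,2-dimethyl-3,4-dihydro-2H-chromen-7-yl]methyl}pyrrolidine-2,5-dione (diastereomer mixture at the two ring carbons) | CC1(C)Oc2cc(CC3C(=O)NC(=O)C3(O)c4ccc(O[Si](C)(C)C(C)(C)C)cc4)ccc2C[C@@H]1O | intermediate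
15 | 3-hydroxy-3-(4-hydroxyphenyl)-4-{[(3S)-3-hydroxy-2,2-dimethyl-3,4-dihydro-2H-chromen-7-yl]methyl}pyrrolidine-2,5-dione (diastereomer mixture at the two ring carbons) | CC1(C)Oc2cc(CC3C(=O)NC(=O)C3(O)c4ccc(O)cc4)ccc2C[C@@H]1O | intermediate
16 | asperimide C, 3-{[(3S)-3-hydroxy-2,2-dimethyl-3,4-dihydro-2H-chromen-7-yl]methyl}-4-(4-hydroxyphenyl)-1H-pyrrole-2,5-dione | CC1(C)Oc2cc(CC3=C(c4ccc(O)cc4)C(=O)NC3=O)ccc2C[C@@H]1O | target

**Step count**
Total: 6 steps. Longest linear sequence: 5 steps (steps 1, 2, 3, 4, 6); step 5 is a side branch.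

**Steps most likely to fail, with fallbacks**

Step 6 (annulation). The risk is that the amide N–H of 12 quenches the ester enolate, or that the imide does not close in the pot. The fallback sets out from 9 and 10. Compound 10 is silylated (TBSCl, imidazole, DMF) to methyl 2-{4-[(tert-butyldimethylsilyl)oxy]phenyl}-2-oxoacetate F1, which carries no N–H. The lithium enolate of 9 is added to it at −78 °C and the hydroxy diester 1-ethyl 4-methyl 3-{4-[(tert-butyldimethylsilyl)oxy]phenyl}-3-hydroxy-2-{[(3S)-3-hydroxy-2,2-dimethyl-3,4-dihydro-2H-chromen-7-yl]methyl}butanedioate F2 is isolated. Nitrogen is then introduced afterwards by ammonolysis and imide closure (NH3 in MeOH, sealed tube, 60 °C), which also cleaves the aryl silyl ether. This gives 15, where the route is rejoined (2 M HCl to 16).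

Step 4 (homoenolate coupling). The risk is protodezincation by the free hydroxyl or β-hydride elimination. The fallback sets out from 7 and replaces the moisture-sensitive zinc reagent with the bench-stable boron homoenolate potassium (3-ethoxy-3-oxopropyl)trifluoroborate in a Suzuki–Miyaura coupling (Pd(OAc)2, RuPhos ligand, K2CO3, toluene/H2O, 85 °C). This runs in aqueous base, where the alcohol is no liability. It gives 9 directly, so the route is rejoined at 9 and no new compound arises (F0).

Step 3 (epoxide opening). The risk is hydride attack at C3 or partial reduction of the C–Br bond. The fallback sets out from 6 and gives up the epoxide as the source of chirality. A Lewis-acid Meinwald rearrangement (ZnBr2, toluene, 60 °C; benzylic C–O cleavage then 1,2-hydride shift) gives 7-bromo-2,2-dimethyl-2H-chromen-3(4H)-one F3. Enantioselective reduction with (R)-2-methyl-CBS-oxazaborolidine and BH3·SMe2, with the quaternary C2 side acting as the large group, returns 7.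

**Further compounds**
F1 | step 6 | methyl 2-{4-[(tert-butyldimethylsilyl)oxy]phenyl}-2-oxoacetate | COC(=O)C(=O)c1ccc(O[Si](C)(C)C(C)(C)C)cc1
F2 | step 6 | 1-ethyl 4-methyl 3-{4-[(tert-butyldimethylsilyl)oxy]phenyl}-3-hydroxy-2-{[(3S)-3-hydroxy-2,2-dimethyl-3,4-dihydro-2H-chromen-7-yl]methyl}butanedioate | CC1(C)Oc2cc(CC(C(=O)OCC)C(O)(C(=O)OC)c3ccc(O[Si](C)(C)C(C)(C)C)cc3)ccc2C[C@@H]1O
F0 | step 4 | none | none
F3 | step 3 | 7-bromo-2,2-dimethyl-2H-chromen-3(4H)-one | CC1(C)Oc2cc(Br)ccc2CC1=O
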